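**Strategy.** In dihydronaphthalene numbering (C1 aryl-bearing, C2/C3 methyl-bearing, ring A the dimethoxybenzo ring), the target is a dehydro-dimer of one C6–C3 unit: ring A with C4, C3 and its methyl, and the pendant aryl ring with C1, C2 and its methyl. The halves are joined only through C2–C3 and C1–C8a; cutting both gives two molecules of (E)-methyl isoeugenol. The key step is an enantioselective oxidative radical-cation formal [4+2] homodimerisation (chiral-anion photoredox catalysis, hydrogen-evolving cobalt co-catalyst) that closes the carbocycle, sets C1 and C2 and installs the C3=C4 alkene in one operation from an achiral, acyclic propenylbenzene.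

Key step: step 1

Assumption: (E)-methyl isoeugenol is bought as the geometrically pure E isomer; the chiral ion-pair photocatalyst is made beforehand by salt metathesis and, being a catalyst, carries no compound number. Abbreviations: Mes-Acr-Me = 9-mesityl-10-methylacridinium; IDPi = N-triflyl imidodiphosphorimidate anion built from two 3,3′-diaryl-BINOL units of the same configuration; dmgBF2 = difluoroboryl-bridged dimethylglyoximate.

Assumption: the sense of induction of the chiral anion cannot be assigned in advance; the enantiomer that gives the drawn configuration is chosen by trial.

Step 1
Reactants: 1 (E)-methyl isoeugenol (two molecules)
Product: 3 (1R,2S)-1-(3,4-dimethoxyphenyl)-6,7-dimethoxy-2,3-dimethyl-1,2-dihydronaphthalene, via β,β′-linked distonic radical cation 2 (not isolated)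
Conditions: [Mes-Acr-Me][IDPi] (5 mol %, used as whichever enantiomer delivers (1R,2S)-3), Co(dmgBF2)2(MeCN)2 (5 mol %), 2,6-di-tert-butylpyridine (10 mol %), 450 nm LEDs, CH2Cl2, −60 °C, argon
Reagents that add atoms: none
Why: Proposed new method: the excited acridinium cation oxidises 1 to its radical cation, which stays ion-paired with the chiral IDPi anion and bonds through its β-carbon to the β-carbon of a second molecule of 1 (C2–C3), giving the distonic radical cation 2; the benzylic cation end of 2 is then attacked by the ring-A carbon para to the 3-methoxy group (C1–C8a), and after proton loss the C4 benzylic radical is captured by divalent cobalt, β-hydride elimination gives the C3=C4 bond, and the cobalt hydride releases H2 with the proton. The closest known reaction types are the radical-cation [2+2] and oxidative [4+2] dimerisations of anethole-type alkenes, the counteranion-directed enantioselective radical-cation cyclopropanation of the same alkenes, and acridinium/cobaloxime acceptorless dehydrogenation; merging them into one enantioselective oxidative [4+2] is the new part. The one ring that closes (C1–C2–C3–C4–C4a–C8a) forms stepwise as a formal [4+2] annulation whose ring-closing event is a 6-endo-trig Friedel–Crafts attack of ring A on the benzylic cation. C2 is set in the β,β′ coupling inside the chiral ion pair (catalyst control, like topicity as in the all-trans [2+2] manifold, so either methyl-bearing carbon leaves the same configuration when the other becomes sp2), and C1 is set in the ring closure by C2, the aryl group taking the pseudo-equatorial position trans to the C2 methyl in a half-chair transition state. The step needs six-ring over cyclobutane closure, para-selective arene attack and no further dehydrogenation to the naphthalene: the 3-methoxy group para to C8a makes the six-ring closure fast and irreversible after proton loss while any cyclobutane is reopened by re-oxidation, the other ortho position is flanked by two substituents, and the absence of a stoichiometric oxidant together with stopping at full conversion of 1 limits over-oxidation.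

**Compound list**

1 | (E)-methyl isoeugenol, 1,2-dimethoxy-4-[(1E)-prop-1-en-1-yl]benzene | COc1ccc(/C=C/C)cc1OC | starting material
2 | β,β′-linked distonic radical cation, (2S,3S)-1,4-bis(3,4-dimethoxyphenyl)-2,3-dimethylbutane carrying a benzylic cation at C1 and a benzylic radical at C4 | COc1ccc([CH+][C@H](C)[C@@H](C)[CH]c2ccc(OC)c(OC)c2)cc1OC | intermediate
3 | (1R,2S)-1-(3,4-dimethoxyphenyl)-6,7-dimethoxy-2,3-dimethyl-1,2-dihydronaphthalene (1,2-trans) | COc1ccc([C@@H]2c3cc(OC)c(OC)cc3C=C(C)[C@H]2C)cc1OC | target

**Totals**

Total step count: 1
Longest linear sequence: 1 step

**Steps most likely to fail**

The route has a single step, so there is one entry.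

Step 1 (labelled as a proposed new method). Three processes may defeat it:
- the chiral anion may not hold the radical cation tightly enough for useful facial discrimination in the β,β′ coupling;
- 1,4-closure to the cyclobutane may outrun the six-ring closure at low temperature;
- the electron-rich product may be dehydrogenated further to the arylnaphthalene.

Fallback in known chemistry: setting out from 1, an achiral anodic oxidation should give the racemic product. The conditions are an undivided cell, carbon anode, platinum cathode, LiClO4 in MeNO2, 2,6-lutidine and room temperature. This is the electrochemical radical-cation dimerisation of propenylbenzenes, with hydrogen evolved at the cathode, and it forms the same two bonds without any chiral controller. It should give racemic trans-1-(3,4-dimethoxyphenyl)-6,7-dimethoxy-2,3-dimethyl-1,2-dihydronaphthalene F1. The enantiomers of F1 are then separated by preparative chromatography on a chiral stationary phase (amylose tris(3,5-dimethylphenylcarbamate), hexane/2-propanol). The (1R,2S) fraction is compound 3, where the fallback rejoins the route.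

**Further compounds**

F1 | step 1 | racemic trans-1-(3,4-dimethoxyphenyl)-6,7-dimethoxy-2,3-dimethyl-1,2-dihydronaphthalene (equal mixture of both enantiomers, written as two components) | COc1ccc([C@@H]2c3cc(OC)c(OC)cc3C=C(C)[C@H]2C)cc1OC.COc1ccc([C@H]2c3cc(OC)c(OC)cc3C=C(C)[C@@H]2C)cc1OC
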